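**Plan**

1. Retrosynthesis: the C8–C3'' bond between ring A of the flavanone and the cyclohexene (numbered C1''(CH3)=C2''–C3''–C4''(aroyl)–C5''(aryl)–C6''H2) is cut first, as a retro-aromatic-Claisen, to a tertiary aryl ether O7–C1''. That ether is cut to a 7-hydroxyflavanone and a C3'' allylic carbonate (retro-Tsuji–Trost). The cyclohexene is cut across C3''–C4'' and C5''–C6'' (retro-Diels–Alder), both enones across Cα=Cβ (retro-aldol), and the flavanone across O1–C2.
2. Forward: one silylated aldehyde feeds both halves. A 2'-hydroxychalcone and a dienyl carbonate build the cyclohexene first. A second chalcone is closed to the flavanone and resolved. The halves are then joined at O7–C1'' and re-joined at C8–C3'' in the same flask, and six silyl ethers are removed.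
3. Enabling feature: ring A has a free 7-OH beside the unsubstituted C8, and the cyclohexene has the allyl triad C1''=C2''–C3''. With O7 on C1'', the array C8=C7–O7–C1''–C2''=C3'' is set for a [3,3] shift that can only deliver C8 to C3'' on the face that carries the oxygen.
4. Stereochemistry: C4''/C5'' trans comes from the E-enone, C3''–O cis to the aroyl group from the endo rule, and the absolute sense from a chiral borate. This oxygen is relayed C3''→C1'' (palladium, double inversion) and returned C1''→C3'' as carbon (suprafacial Claisen), so ring A ends cis to the aroyl group. Flavanone C2 (S) is selected by kinetic resolution.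

Key step: step 12

Assumption: the sense of induction of the (R,R)-TsDPEN catalyst in step 10 is assigned by analogy with simpler flavanones; if it proves opposite, the mirror-image ligand is used and nothing else changes. The enantiomer of the VANOL borate that gives adduct 10 is used in step 6.

Abbreviations: TBS = tert-butyldimethylsilyl; prenyl = 3-methylbut-2-en-1-yl.

**Route**

Step 1
Reactants: 1 2,4-dihydroxyacetophenone; 2 prenyl bromide (1-bromo-3-methylbut-2-ene)
Product: 3 2,4-dihydroxy-3-prenylacetophenone
Conditions: DBU, THF, 0 °C → rt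
Reagents that add atoms: none
Why: Nuclear prenylation (C-alkylation of the ambident resorcinolate) should take place mainly at C3, the carbon flanked by both oxygens, while the chelated 2-OH resists O-alkylation.

Step 2
Reactants: 3 2,4-dihydroxy-3-prenylacetophenone
Product: 4 4-O-TBS-2-hydroxy-3-prenylacetophenone
Conditions: TBSCl (1.1 equiv), imidazole, DMF, 0 °C
Reagents that add atoms: tert-butyldimethylsilyl chloride, CC(C)(C)[Si](C)(C)Cl
Why: Silyl ether formation should occur only at the free 4-OH because the 2-OH is held in a hydrogen bond to the acetyl carbonyl.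

Step 3
Reactants: 5 2,4-dihydroxybenzaldehyde
Product: 6 2,4-bis(TBS-oxy)benzaldehyde
Conditions: TBSCl (2.5 equiv), imidazole, DMF, rt
Reagents that add atoms: tert-butyldimethylsilyl chloride, CC(C)(C)[Si](C)(C)Cl
Why: Exhaustive silyl ether formation with excess silyl chloride and imidazole should also capture the chelated ortho-hydroxyl.

Step 4
Reactants: 4 4-O-TBS-2-hydroxy-3-prenylacetophenone; 6 2,4-bis(TBS-oxy)benzaldehyde
Product: 7 tris-TBS 2'-hydroxychalcone (E)
Conditions: LiN(SiMe3)2 (2.2 equiv), THF, −78 °C; then 6, −78 °C → rt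
Reagents that add atoms: none
Why: A Claisen–Schmidt (aldol) condensation run with a non-nucleophilic amide base spares the aryl silyl ethers, and E1cB loss of hydroxide from the lithium aldolate should give the conjugated E-enone.

Step 5
Reactants: 8 3-methylbut-2-enal
Product: 9 methyl (1E)-3-methylbuta-1,3-dien-1-yl carbonate
Conditions: KOtBu, THF, −78 °C; then ClCO2Me, −78 → 0 °C
Reagents that add atoms: methyl chloroformate, COC(=O)Cl
Why: γ-Deprotonation of the s-trans enal gives the (E)-dienolate, whose oxygen terminus is acylated by the chloroformate (O-acylation of a dienolate).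

Step 6
Reactants: 7 tris-TBS 2'-hydroxychalcone; 9 dienyl methyl carbonate
Product: 10 endo cyclohexenyl carbonate (2'-OH free)
Conditions: VANOL (20 mol%, enantiomer chosen for the configuration of 10), BH3·THF (20 mol%), AcOH (20 mol%), THF, rt; then 7 and 9, PhCF3, rt
Reagents that add atoms: none
Why: In this borate-promoted asymmetric Diels–Alder reaction the boron chelate of the 2'-hydroxy ketone activates the enone, the 1-carbonato and 3-methyl groups of 9 both send its CH2 terminus to the β-carbon, the endo transition state puts the C3'' carbonate cis to the C4'' aroyl group, the E-enone gives C4''/C5'' trans, and the chiral borate shields one enone face to set the absolute configuration.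

Step 7
Reactants: 10 endo cyclohexenyl carbonate (2'-OH free)
Product: 11 tetrakis-TBS cyclohexenyl carbonate
Conditions: TBSOTf, 2,6-lutidine, CH2Cl2, −78 → 0 °C
Reagents that add atoms: tert-butyldimethylsilyl trifluoromethanesulfonate, CC(C)(C)[Si](C)(C)OS(=O)(=O)C(F)(F)F
Why: Silyl ether formation with the silyl triflate should cap the chelated, hindered 2'-OH at low temperature with only a weak hindered base present, so that the β-carbonato ketone is not eliminated and the phenol cannot later attack C3'' of the π-allyl complex.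

Step 8
Reactants: 12 4-benzyloxy-2-hydroxyacetophenone; 6 2,4-bis(TBS-oxy)benzaldehyde
Product: 13 7-O-benzyl bis-TBS 2'-hydroxychalcone (E)
Conditions: LiN(SiMe3)2 (2.2 equiv), THF, −78 °C; then 6, −78 °C → rt
Reagents that add atoms: none
Why: The same amide-base Claisen–Schmidt condensation as in step 4 should give the E-enone without loss of the silyl ethers.

Step 9
Reactants: 13 7-O-benzyl bis-TBS 2'-hydroxychalcone
Product: 14 racemic 7-benzyloxy flavanone
Conditions: NaOAc, EtOH, 60 °C
Reagents that add atoms: none
Why: Buffered chalcone–flavanone isomerisation (6-endo-trig intramolecular oxa-Michael addition of the 2'-phenol) closes the pyranone ring and forms C2 as the racemate.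

Step 10
Reactants: 14 racemic 7-benzyloxy flavanone
Product: 15 (2S)-7-benzyloxy flavanone
Conditions: RuCl(p-cymene)[(R,R)-TsDPEN] (1 mol%), HCO2H/Et3N (5:2), EtOAc, rt, stopped near 55% conversion
Reagents that add atoms: none
Why: In this kinetic resolution by asymmetric transfer hydrogenation (Noyori–Ikariya type) the catalyst should reduce the (2R)-ketone to the cis-flavan-4-ol much faster than the (2S)-ketone, which is recovered, so the C2 configuration is selected here and not made.

Step 11
Reactants: 15 (2S)-7-benzyloxy flavanone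
Product: 16 (2S)-7-hydroxy flavanone bis-TBS ether
Conditions: H2 (1 atm), Pd on carbon (Pd/C), EtOAc, rt
Reagents that add atoms: none
Why: Hydrogenolysis of the benzyl aryl ether frees the 7-OH under neutral conditions that leave the aryl silyl ethers and the C2 stereocenter untouched, and it is done here because this fragment has no alkene.

Step 12
Reactants: 11 tetrakis-TBS cyclohexenyl carbonate; 16 (2S)-7-hydroxy flavanone bis-TBS ether (1.1 equiv)
Product: 18 C8-linked hexakis-TBS adduct (7-OH free), via tertiary O7–C1'' aryl ether 17 (not isolated)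
Conditions: Pd(PPh3)4 (5 mol%), toluene, 0 °C → rt; then 90 °C
Reagents that add atoms: none
Why: Zerovalent palladium ionises the C3'' carbonate with inversion to a π-allyl complex spanning C1''–C3'' (metal on the face away from the aroyl group); the methoxide released with CO2 deprotonates the 7-OH of 16 (a vinylogous acid), and the phenoxide attacks anti to the metal at C1'', the terminus remote from the electron-withdrawing aroyl group and not screened by it, so that ether 17 carries O7 on the aroyl face (net retention with 1,3-transposition). On warming, 17 should undergo an aromatic Claisen ([3,3]) rearrangement through the array C8=C7–O7–C1''–C2''=C3'' in a boat-like transition state, breaking O7–C1'', forming C8–C3'' and, after tautomerisation of the dienone, restoring the 7-phenol. The closest known reaction types are the Tsuji–Trost O-allylation of phenols at the more substituted allyl terminus and the thermal Claisen rearrangement of tertiary allyl aryl ethers, including its 1,3-chirality transfer in cyclohex-2-enyl aryl ethers. No ring is closed, since the cyclic array exists only in the transition state. The new stereocenter C3'' is fixed by the configuration of C1''–O7, because the shift is suprafacial across one face of the cyclohexene, which places ring A cis to the C4'' aroyl group and trans to the C5'' aryl group, while the C1'' stereocenter is consumed. The step needs O-attack at C1'' and not C3'' and migration to C8 and not C6: a C3'' ether that forms is returned to the π-allyl complex by the palladium still present and cannot rearrange at this temperature, and C8 is preferred because the C7–C8 bond of a 7-oxychroman-4-one has the higher double-bond character.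

Step 13
Reactants: 18 C8-linked hexakis-TBS adduct
Product: 19 target compound
Conditions: HF·pyridine, pyridine, THF, 0 °C → rt
Reagents that add atoms: none
Why: Fluoride-mediated desilylation should cleave all six aryl silyl ethers under buffered, weakly acidic conditions that neither open the flavanone ring nor epimerise C4'' nor cyclise the prenyl group onto a neighbouring phenol.

**Compound list**

1 | 1-(2,4-dihydroxyphenyl)ethan-1-one | CC(=O)c1ccc(O)cc1O | starting material
2 | 1-bromo-3-methylbut-2-ene (prenyl bromide) | CC(C)=CCBr | starting material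
3 | 1-[2,4-dihydroxy-3-(3-methylbut-2-en-1-yl)phenyl]ethan-1-one | CC(=O)c1ccc(O)c(CC=C(C)C)c1O | intermediate
4 | 1-[4-(TBS-oxy)-2-hydroxy-3-(3-methylbut-2-en-1-yl)phenyl]ethan-1-one | CC(=O)c1ccc(O[Si](C)(C)C(C)(C)C)c(CC=C(C)C)c1O | intermediate
5 | 2,4-dihydroxybenzaldehyde | O=Cc1ccc(O)cc1O | starting material
6 | 2,4-bis(TBS-oxy)benzaldehyde | O=Cc1ccc(O[Si](C)(C)C(C)(C)C)cc1O[Si](C)(C)C(C)(C)C | intermediate
7 | (E)-1-[4-(TBS-oxy)-2-hydroxy-3-prenylphenyl]-3-[2,4-bis(TBS-oxy)phenyl]prop-2-en-1-one | CC(C)=CCc1c(O[Si](C)(C)C(C)(C)C)ccc(C(=O)/C=C/c2ccc(O[Si](C)(C)C(C)(C)C)cc2O[Si](C)(C)C(C)(C)C)c1O | intermediate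
8 | 3-methylbut-2-enal | CC(C)=CC=O | starting material
9 | methyl (1E)-3-methylbuta-1,3-dien-1-yl carbonate | C=C(C)/C=C/OC(=O)OC | intermediate
10 | methyl (3''S,4''R,5''S)-4''-[4-(TBS-oxy)-2-hydroxy-3-prenylbenzoyl]-5''-[2,4-bis(TBS-oxy)phenyl]-1''-methylcyclohex-1''-en-3''-yl carbonate (carbonate cis to aroyl, aryl trans to aroyl) | CC(C)=CCc1c(O[Si](C)(C)C(C)(C)C)ccc(C(=O)[C@H]2[C@@H](OC(=O)OC)C=C(C)C[C@@H]2c2ccc(O[Si](C)(C)C(C)(C)C)cc2O[Si](C)(C)C(C)(C)C)c1O | intermediate
11 | methyl (3''S,4''R,5''S)-4''-[2,4-bis(TBS-oxy)-3-prenylbenzoyl]-5''-[2,4-bis(TBS-oxy)phenyl]-1''-methylcyclohex-1''-en-3''-yl carbonate | CC(C)=CCc1c(O[Si](C)(C)C(C)(C)C)ccc(C(=O)[C@H]2[C@@H](OC(=O)OC)C=C(C)C[C@@H]2c2ccc(O[Si](C)(C)C(C)(C)C)cc2O[Si](C)(C)C(C)(C)C)c1O[Si](C)(C)C(C)(C)C | intermediate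
12 | 1-[4-(benzyloxy)-2-hydroxyphenyl]ethan-1-one | CC(=O)c1ccc(OCc2ccccc2)cc1O | starting material
13 | (E)-1-[4-(benzyloxy)-2-hydroxyphenyl]-3-[2,4-bis(TBS-oxy)phenyl]prop-2-en-1-one | O=C(/C=C/c1ccc(O[Si](C)(C)C(C)(C)C)cc1O[Si](C)(C)C(C)(C)C)c1ccc(OCc2ccccc2)cc1O | intermediate
14 | racemic 7-(benzyloxy)-2-[2,4-bis(TBS-oxy)phenyl]chroman-4-one | O=C1CC(c2ccc(O[Si](C)(C)C(C)(C)C)cc2O[Si](C)(C)C(C)(C)C)Oc2cc(OCc3ccccc3)ccc12 | intermediate
15 | (2S)-7-(benzyloxy)-2-[2,4-bis(TBS-oxy)phenyl]chroman-4-one | O=C1C[C@@H](c2ccc(O[Si](C)(C)C(C)(C)C)cc2O[Si](C)(C)C(C)(C)C)Oc2cc(OCc3ccccc3)ccc12 | intermediate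
16 | (2S)-2-[2,4-bis(TBS-oxy)phenyl]-7-hydroxychroman-4-one | O=C1C[C@@H](c2ccc(O[Si](C)(C)C(C)(C)C)cc2O[Si](C)(C)C(C)(C)C)Oc2cc(O)ccc12 | intermediate
17 | (2S)-2-[2,4-bis(TBS-oxy)phenyl]-7-{[(1''S,4''S,5''S)-4''-[2,4-bis(TBS-oxy)-3-prenylbenzoyl]-5''-[2,4-bis(TBS-oxy)phenyl]-1''-methylcyclohex-2''-en-1''-yl]oxy}chroman-4-one (O7 on C1'' cis to the C4'' aroyl group) | CC(C)=CCc1c(O[Si](C)(C)C(C)(C)C)ccc(C(=O)[C@H]2C=C[C@@](C)(Oc3ccc4c(c3)O[C@H](c3ccc(O[Si](C)(C)C(C)(C)C)cc3O[Si](C)(C)C(C)(C)C)CC4=O)C[C@@H]2c2ccc(O[Si](C)(C)C(C)(C)C)cc2O[Si](C)(C)C(C)(C)C)c1O[Si](C)(C)C(C)(C)C | intermediate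
18 | (2S)-2-[2,4-bis(TBS-oxy)phenyl]-8-{(3''S,4''R,5''S)-4''-[2,4-bis(TBS-oxy)-3-prenylbenzoyl]-5''-[2,4-bis(TBS-oxy)phenyl]-1''-methylcyclohex-1''-en-3''-yl}-7-hydroxychroman-4-one | CC(C)=CCc1c(O[Si](C)(C)C(C)(C)C)ccc(C(=O)[C@H]2[C@@H](c3c(O)ccc4c3O[C@H](c3ccc(O[Si](C)(C)C(C)(C)C)cc3O[Si](C)(C)C(C)(C)C)CC4=O)C=C(C)C[C@@H]2c2ccc(O[Si](C)(C)C(C)(C)C)cc2O[Si](C)(C)C(C)(C)C)c1O[Si](C)(C)C(C)(C)C | intermediate
19 | (2S)-8-{(3''S,4''R,5''S)-4''-(2,4-dihydroxy-3-prenylbenzoyl)-5''-(2,4-dihydroxyphenyl)-1''-methylcyclohex-1''-en-3''-yl}-2-(2,4-dihydroxyphenyl)-7-hydroxychroman-4-one | CC(C)=CCc1c(O)ccc(C(=O)[C@H]2[C@@H](c3c(O)ccc4c3O[C@H](c3ccc(O)cc3O)CC4=O)C=C(C)C[C@@H]2c2ccc(O)cc2O)c1O | target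

**Totals and risks**

Total steps: 13. Longest linear sequence: 7 steps (1 → 3 → 4 → 7 → 10 → 11 → 18 → 19; the flavanone branch 5 → 6 → 13 → 14 → 15 → 16 → 18 → 19 is equally long).

Steps most likely to fail:

Step 12. The phenoxide may add to C3'' of the π-allyl complex instead of C1'' and not be returned fast enough, the complex may lose a proton from C4'' or C6'' to give a diene, or the shift may go to C6 instead of C8. The fallback uses no palladium and no ether. Setting out from 11 and 16, a Lewis-acid Friedel–Crafts allylation (BF3·OEt2, CH2Cl2, −40 → 0 °C) ionises the carbonate to the C1''–C3'' allyl cation, which ring A attacks directly through C8, the position between its two oxygens. Bonding at the secondary terminus C3'' is expected. Pseudoaxial approach trans to the C5'' aryl group would give the needed isomer, but approach anti to the neighbouring aroyl group competes, so this fallback gives up the stereochemical relay and the C3'' epimer would be removed by chromatography. It makes no new compound (F0) and comes back to the route at 18.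

Step 6. The chiral borate may give insufficient endo preference or enantioface discrimination with the carbonate-bearing diene, or the Lewis acid may ionise the allylic carbonate. The fallback replaces catalyst control by a covalent resolving group that is also the leaving group. Setting out from 8, the potassium dienolate is trapped with (1R,2S,5R)-menthyl chloroformate to give the dienyl menthyl carbonate F1. Its Diels–Alder reaction with 7 under the achiral promoter B(OPh)3 (toluene, rt) should give the endo adducts as two diastereomers that differ in the sense of the ring stereocenters. The one with the ring configuration of 10, the endo menthyl carbonate F2, is separated by chromatography or crystallisation. Silylation as in step 7 gives the tetrakis-TBS menthyl carbonate F3, which takes the place of 11 in step 12 and comes back to the route at 18.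

Step 10. The selectivity factor may be too low for a flavanone with a hindered ortho-silyloxyaryl group, so that ketone of high enantiomeric purity is recovered only at high conversion. The fallback makes C2 by asymmetric catalysis instead of resolution. Setting out from 12, C-carboxylation (NaH, di-tert-butyl dicarbonate, THF) gives the tert-butyl β-keto ester F4. Knoevenagel condensation with 6 (piperidinium acetate, toluene) gives the alkylidene β-keto ester F5. Intramolecular oxa-Michael addition under a cinchona-derived bifunctional thiourea (toluene, −25 °C; the pseudoenantiomer that leads to the 2S series) gives the 3-carboxylated flavanone F6. Acid-mediated loss of the tert-butyl ester and decarboxylation (TsOH, toluene, 80 °C) then comes back to the route at 15.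

Further compounds
F0 | step 12 | none | none
F1 | step 6 | (1E)-3-methylbuta-1,3-dien-1-yl (1R,2S,5R)-menthyl carbonate | C=C(C)/C=C/OC(=O)O[C@@H]1C[C@H](C)CC[C@H]1C(C)C
F2 | step 6 | (1R,2S,5R)-menthyl (3''S,4''R,5''S)-4''-[4-(TBS-oxy)-2-hydroxy-3-prenylbenzoyl]-5''-[2,4-bis(TBS-oxy)phenyl]-1''-methylcyclohex-1''-en-3''-yl carbonate | CC(C)=CCc1c(O[Si](C)(C)C(C)(C)C)ccc(C(=O)[C@H]2[C@@H](OC(=O)O[C@@H]3C[C@H](C)CC[C@H]3C(C)C)C=C(C)C[C@@H]2c2ccc(O[Si](C)(C)C(C)(C)C)cc2O[Si](C)(C)C(C)(C)C)c1O
F3 | step 6 | (1R,2S,5R)-menthyl (3''S,4''R,5''S)-4''-[2,4-bis(TBS-oxy)-3-prenylbenzoyl]-5''-[2,4-bis(TBS-oxy)phenyl]-1''-methylcyclohex-1''-en-3''-yl carbonate | CC(C)=CCc1c(O[Si](C)(C)C(C)(C)C)ccc(C(=O)[C@H]2[C@@H](OC(=O)O[C@@H]3C[C@H](C)CC[C@H]3C(C)C)C=C(C)C[C@@H]2c2ccc(O[Si](C)(C)C(C)(C)C)cc2O[Si](C)(C)C(C)(C)C)c1O[Si](C)(C)C(C)(C)C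
F4 | step 10 | tert-butyl 3-[4-(benzyloxy)-2-hydroxyphenyl]-3-oxopropanoate | CC(C)(C)OC(=O)CC(=O)c1ccc(OCc2ccccc2)cc1O
F5 | step 10 | tert-butyl 2-[4-(benzyloxy)-2-hydroxybenzoyl]-3-[2,4-bis(TBS-oxy)phenyl]prop-2-enoate | CC(C)(C)OC(=O)C(=Cc1ccc(O[Si](C)(C)C(C)(C)C)cc1O[Si](C)(C)C(C)(C)C)C(=O)c1ccc(OCc2ccccc2)cc1O
F6 | step 10 | tert-butyl (2S)-7-(benzyloxy)-2-[2,4-bis(TBS-oxy)phenyl]-4-oxochromane-3-carboxylate | O=C1C(C(=O)OC(C)(C)C)[C@@H](c2ccc(O[Si](C)(C)C(C)(C)C)cc2O[Si](C)(C)C(C)(C)C)Oc2cc(OCc3ccccc3)ccc12
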